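Ring A is built onto ring B, not coupled to it. With ring A counted from its bridge-bearing carbon 1 to its carbonyl carbon 6 (acetyl on carbon 5), carbon 6, carbon 1, the bridge CH2 and the ortho phenol oxygen of ring B are a masked dihydrocoumarin, and carbons 2 to 5 plus the acetyl group a masked gem-dimethyl enol lactone. The enolate of 5,7-bis(benzyloxy)chroman-2-one opens 3,3,6-trimethylpyran-2,4-dione and the freed diketone closes onto the aryl ester: one operation forms the bonds between carbons 1 and 2 and between carbons 5 and 6, closes ring A and frees the phenol.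

Key step: step 6

Assumption: the target SMILES shows one enol tautomer of each triketone ring; the tautomers interconvert, the target has no stereocentre, and every acylfilicinic unit below is drawn in that same tautomer.

Step 1
Reactants: 1 phloroglucinol; 2 acrylic acid
Product: 4 5,7-dihydroxychroman-2-one, via 3-(2,4,6-trihydroxyphenyl)propanoic acid 3 (not isolated)
Conditions: acrylic acid (1.1 equiv), Amberlyst-15 (sulfonated polystyrene resin), toluene, 110 °C, Dean–Stark
Reagents that add atoms: none
Why: Acid-catalysed Friedel–Crafts conjugate addition of the very electron-rich arene to acrylic acid should give 3, which lactonises onto a neighbouring hydroxyl under water removal (hydroarylation then lactonisation), and since the three ring carbons are equivalent there is no regiochemical issue.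

Step 2
Reactants: 4 5,7-dihydroxychroman-2-one
Product: 5 5,7-bis(benzyloxy)chroman-2-one
Conditions: BnBr (2.3 equiv), K2CO3, dry acetone, 56 °C
Reagents that add atoms: benzyl bromide, BrCc1ccccc1
Why: Williamson etherification of both phenols under anhydrous carbonate, conditions under which the aryl lactone should stay closed, removes every acidic O–H before the enolate chemistry of step 6.

Step 3
Reactants: 6 tert-butyl 3-oxobutanoate
Product: 8 tert-butyl 2,2-dimethyl-3-oxobutanoate, via tert-butyl 2-methyl-3-oxobutanoate 7 (not isolated)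
Conditions: MeI (2.5 equiv), K2CO3, DMF, 23 → 45 °C
Reagents that add atoms: iodomethane, CI
Why: Acetoacetic ester alkylation carried out twice at C2, the only carbon acidic enough for carbonate, installs the gem-dimethyl group and blocks C2 so that step 4 can only enolise the methyl ketone.

Step 4
Reactants: 8 tert-butyl 2,2-dimethyl-3-oxobutanoate
Product: 10 tert-butyl 2,2-dimethyl-3,5-dioxohexanoate, via hemiaminal adduct 9 (not isolated)
Conditions: LiN(SiMe3)2 (1.1 equiv), THF, −78 °C; MeC(O)N(OMe)Me (1.2 equiv), −78 → 0 °C; 1 M HCl
Reagents that add atoms: N-methoxy-N-methylacetamide, CC(=O)N(C)OC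
Why: The lithium enolate of the methyl ketone, the sole enolisable site of 8, should be C-acylated by the Weinreb amide (crossed Claisen-type acylation) through the chelated adduct 9, which persists until the quench and so prevents proton exchange with the more acidic diketone.

Step 5
Reactants: 10 tert-butyl 2,2-dimethyl-3,5-dioxohexanoate
Product: 12 3,3,6-trimethylpyran-2,4-dione, via 2,2-dimethyl-3,5-dioxohexanoic acid 11 (not isolated)
Conditions: CF3CO2H, (CF3CO)2O, CH2Cl2, 0 → 23 °C
Reagents that add atoms: none
Why: Acidolysis of the tert-butyl ester should give 11, whose carboxyl group is activated by trifluoroacetic anhydride and captured by the enol oxygen of the C5 ketone (enol lactonisation, 6-exo-trig), while the quaternary C3 forbids tautomerisation to a hydroxypyrone and keeps the product an acylating enol lactone.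

Step 6
Reactants: 5 5,7-bis(benzyloxy)chroman-2-one; 12 3,3,6-trimethylpyran-2,4-dione
Product: 14 2-acetyl-6-{[2,4-bis(benzyloxy)-6-hydroxyphenyl]methyl}-3,5-dihydroxy-4,4-dimethylcyclohexa-2,5-dien-1-one, via C-acylated lactone 13 (not isolated)
Conditions: LiN(SiMe3)2 (1.05 equiv), THF, −78 °C; 12 (1.1 equiv), −78 °C; LiN(SiMe3)2 (1.1 equiv), −78 → 23 °C; 1 M HCl
Reagents that add atoms: none
Why: Proposed new method: the lithium enolate of 5, whose nucleophilic carbon becomes ring A carbon 1, should add to the enol-ester carbonyl of 12 (the future ring A carbon 2), and collapse of the adduct expels the enol oxygen, which unmasks the acetyl group and leaves 13 as a diketone anion centred on the future ring A carbon 5, while the second portion of base removes the now doubly activated hydrogen at carbon 1. On warming, carbon 5 should acylate the aryl lactone carbonyl (ring A carbon 6) with loss of the ring B phenoxide, either directly or through the acylketene formed by elimination of the aryloxide, and the acidic triketone is trapped as its enolate, which makes the closure irreversible. The closest known reaction types are the Fujimoto–Belleau opening of an enol lactone by a carbon nucleophile and the Dieckmann (Claisen) closure onto an aryl ester, but their combination in one acyl transfer between two lactones has no direct precedent. Ring A closes by 6-exo-trig attack of the diketone enolate carbon on carbon 6 (enolexo with respect to the acetyl-side enolate), and no stereocentre is formed because the transient centre at carbon 1 in 13 ends as an sp2 carbon. The step needs attack at the lactone carbonyl of 12 and not at its ring ketone (the future carbon 4) or its methyl-bearing enone carbon, which the higher electrophilicity of the enol ester towards a hard lithium enolate at −78 °C should secure, and it needs closure through carbon 5 instead of the acetyl methyl carbon, for which the six- versus eight-membered ring and the much greater acidity of the central diketone carbon speak. Proton transfer from the methyl group of 12 is the main competitor and is countered by pre-forming the enolate at low temperature, by adding the second portion of base only after 12 has been consumed, and by the fact that any dienolate of 12 is re-protonated by the more acidic 13.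

Step 7
Reactants: 14 2-acetyl-6-{[2,4-bis(benzyloxy)-6-hydroxyphenyl]methyl}-3,5-dihydroxy-4,4-dimethylcyclohexa-2,5-dien-1-one
Product: 15 2-acetyl-6-{[2,4-bis(benzyloxy)-5-butanoyl-6-hydroxyphenyl]methyl}-3,5-dihydroxy-4,4-dimethylcyclohexa-2,5-dien-1-one
Conditions: PrCOCl (1.2 equiv), TiCl4 (3 equiv), CH2Cl2, −40 → 0 °C; 1 M HCl
Reagents that add atoms: butanoyl chloride, CCCC(=O)Cl
Why: Friedel–Crafts acylation of the electron-rich ring B should occur ortho to the titanium phenoxide while ring A is held as its titanium chelate, and attack at the other free ring carbon or loss of a benzyl group would do no harm because both sites become equivalent once the benzyl groups are removed in step 8.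

Step 8
Reactants: 15 2-acetyl-6-{[2,4-bis(benzyloxy)-5-butanoyl-6-hydroxyphenyl]methyl}-3,5-dihydroxy-4,4-dimethylcyclohexa-2,5-dien-1-one
Product: 16 2-acetyl-6-[(3-butanoyl-2,4,6-trihydroxyphenyl)methyl]-3,5-dihydroxy-4,4-dimethylcyclohexa-2,5-dien-1-one
Conditions: H2 (1 atm), Pd/C, EtOAc–MeOH, 23 °C
Reagents that add atoms: none
Why: Hydrogenolysis over palladium on carbon should cleave both benzyl aryl ethers, whereas the hydrogen-bonded aryl ketone and the fully substituted vinylogous acid of ring A are inert at 1 atm and 23 °C.

Step 9
Reactants: 17 1-(2,4,6-trihydroxyphenyl)propan-1-one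
Product: 19 3,5-dihydroxy-4,4-dimethyl-2-propanoylcyclohexa-2,5-dien-1-one (propanoylfilicinic acid), via C-monomethyl ketone 18 (not isolated)
Conditions: MeI (2.2 equiv), NaOMe (3 equiv), MeOH, 0 → 23 °C; 1 M HCl
Reagents that add atoms: iodomethane, CI
Why: Two successive C-methylations of the acylphloroglucinol anion at the same ring carbon (dearomatising alkylation) are the classical entry to acylfilicinic acids, and a limited amount of MeI should hold back further methylation.

Step 10
Reactants: 19 3,5-dihydroxy-4,4-dimethyl-2-propanoylcyclohexa-2,5-dien-1-one; 16 2-acetyl-6-[(3-butanoyl-2,4,6-trihydroxyphenyl)methyl]-3,5-dihydroxy-4,4-dimethylcyclohexa-2,5-dien-1-one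
Product: 22 target CNP0315613.0, via Mannich base 20 (not isolated), via methylidene trione 21 (not isolated)
Conditions: 19, Me2N=CH2 I (1.05 equiv), MeCN, 0 → 23 °C; then 16 (1.0 equiv), 45 °C
Reagents that add atoms: N,N-dimethylmethyleneiminium iodide, C[N+](C)=C.[I-]
Why: Mannich aminomethylation of the only free ring carbon of 19 should give 20, which loses dimethylamine to the Michael acceptor 21 that is trapped by the last nucleophilic ring carbon of 16 (Mannich reaction then Michael addition, the usual way to methylene-bridge acylphloroglucinols), and pre-forming the electrophile on 19 without strong base should limit homo-coupling and bridge exchange.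

Compound list
1 | phloroglucinol (benzene-1,3,5-triol) | Oc1cc(O)cc(O)c1 | starting material
2 | acrylic acid | C=CC(=O)O | starting material
3 | 3-(2,4,6-trihydroxyphenyl)propanoic acid (not isolated) | OC(=O)CCc1c(O)cc(O)cc1O | intermediate
4 | 5,7-dihydroxychroman-2-one | O=C1CCc2c(O)cc(O)cc2O1 | intermediate
5 | 5,7-bis(benzyloxy)chroman-2-one | O=C1CCc2c(OCc3ccccc3)cc(OCc3ccccc3)cc2O1 | intermediate
6 | tert-butyl 3-oxobutanoate | CC(=O)CC(=O)OC(C)(C)C | starting material
7 | tert-butyl 2-methyl-3-oxobutanoate (racemic, not isolated) | CC(=O)C(C)C(=O)OC(C)(C)C | intermediate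
8 | tert-butyl 2,2-dimethyl-3-oxobutanoate | CC(=O)C(C)(C)C(=O)OC(C)(C)C | intermediate
9 | tert-butyl 5-hydroxy-5-[methoxy(methyl)amino]-2,2-dimethyl-3-oxohexanoate (racemic, lithium alkoxide in the flask, not isolated) | CC(O)(CC(=O)C(C)(C)C(=O)OC(C)(C)C)N(C)OC | intermediate
10 | tert-butyl 2,2-dimethyl-3,5-dioxohexanoate | CC(=O)CC(=O)C(C)(C)C(=O)OC(C)(C)C | intermediate
11 | 2,2-dimethyl-3,5-dioxohexanoic acid (not isolated) | CC(=O)CC(=O)C(C)(C)C(=O)O | intermediate
12 | 3,3,6-trimethylpyran-2,4-dione | CC1=CC(=O)C(C)(C)C(=O)O1 | intermediate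
13 | 5,7-bis(benzyloxy)-3-(2,2-dimethyl-3,5-dioxohexanoyl)chroman-2-one (racemic, dianion in the flask, not isolated) | CC(=O)CC(=O)C(C)(C)C(=O)C1Cc2c(OCc3ccccc3)cc(OCc3ccccc3)cc2OC1=O | intermediate
14 | 2-acetyl-6-{[2,4-bis(benzyloxy)-6-hydroxyphenyl]methyl}-3,5-dihydroxy-4,4-dimethylcyclohexa-2,5-dien-1-one | CC(=O)C1=C(O)C(C)(C)C(O)=C(Cc2c(O)cc(OCc3ccccc3)cc2OCc2ccccc2)C1=O | intermediate
15 | 2-acetyl-6-{[2,4-bis(benzyloxy)-5-butanoyl-6-hydroxyphenyl]methyl}-3,5-dihydroxy-4,4-dimethylcyclohexa-2,5-dien-1-one | CCCC(=O)c1c(O)c(CC2=C(O)C(C)(C)C(O)=C(C(C)=O)C2=O)c(OCc2ccccc2)cc1OCc1ccccc1 | intermediate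
16 | 2-acetyl-6-[(3-butanoyl-2,4,6-trihydroxyphenyl)methyl]-3,5-dihydroxy-4,4-dimethylcyclohexa-2,5-dien-1-one | CCCC(=O)c1c(O)c(CC2=C(O)C(C)(C)C(O)=C(C(C)=O)C2=O)c(O)cc1O | intermediate
17 | 1-(2,4,6-trihydroxyphenyl)propan-1-one | CCC(=O)c1c(O)cc(O)cc1O | starting material
18 | 1-(2,4,6-trihydroxy-3-methylphenyl)propan-1-one (not isolated) | CCC(=O)c1c(O)cc(O)c(C)c1O | intermediate
19 | 3,5-dihydroxy-4,4-dimethyl-2-propanoylcyclohexa-2,5-dien-1-one | CCC(=O)C1=C(O)C(C)(C)C(O)=CC1=O | intermediate
20 | 6-[(dimethylamino)methyl]-3,5-dihydroxy-4,4-dimethyl-2-propanoylcyclohexa-2,5-dien-1-one (not isolated) | CCC(=O)C1=C(O)C(C)(C)C(O)=C(CN(C)C)C1=O | intermediate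
21 | 5-hydroxy-4,4-dimethyl-2-methylidene-6-propanoylcyclohex-5-ene-1,3-dione (not isolated) | CCC(=O)C1=C(O)C(C)(C)C(=O)C(=C)C1=O | intermediate
22 | target CNP0315613.0: butanoylphloroglucinol ring B carrying one CH2-linked acetylfilicinic acid (ring A) and one CH2-linked propanoylfilicinic acid (ring C) | CCCC(=O)c1c(O)c(CC2=C(O)C(C)(C)C(O)=C(C(C)=O)C2=O)c(O)c(CC2=C(O)C(C)(C)C(O)=C(C(=O)CC)C2=O)c1O | target

Total step count: 10 steps.
Longest linear sequence: 7 steps (steps 3, 4, 5, 6, 7, 8 and 10, from tert-butyl 3-oxobutanoate 6).

Steps most likely to fail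

Step 6. The lactone enolate may deprotonate the methyl group of 12 instead of acylating, may add in conjugate fashion to the methyl-bearing enone carbon, or the acylated lactone may not ring-close. The fallback attaches ring A by known chemistry instead of building it. It sets out from phloroglucinol 1, which is acylated with butanoyl chloride and AlCl3 (Friedel–Crafts) to 1-(2,4,6-trihydroxyphenyl)butan-1-one F1. Commercial 1-(2,4,6-trihydroxyphenyl)ethanone is gem-dimethylated with MeI and NaOMe, as in step 9, to 2-acetyl-3,5-dihydroxy-4,4-dimethylcyclohexa-2,5-dien-1-one F2. F2 is aminomethylated with Me2N=CH2 I to the Mannich base 2-acetyl-6-[(dimethylamino)methyl]-3,5-dihydroxy-4,4-dimethylcyclohexa-2,5-dien-1-one F3. On warming with an excess of F1, F3 should lose the amine and alkylate one of the two equivalent ring carbons of F1. The fallback comes back to the route at 16, so that steps 1 to 8 fall away.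

Step 7. The Lewis acid may strip or shift benzyl groups, the ring A enols may be O-acylated in place of C-acylation of ring B, or the methylene bridge may be cleaved under acid. The fallback sets out from 14 and reverses the order of events. Hydrogenolysis (H2, Pd/C) first gives the triol 2-acetyl-3,5-dihydroxy-4,4-dimethyl-6-[(2,4,6-trihydroxyphenyl)methyl]cyclohexa-2,5-dien-1-one F4, whose two free ring carbons are equivalent. A Houben–Hoesch reaction with butanenitrile (ZnCl2, HCl, Et2O, 0 °C) then gives the ketimine 2-acetyl-6-{[3-(1-iminobutyl)-2,4,6-trihydroxyphenyl]methyl}-3,5-dihydroxy-4,4-dimethylcyclohexa-2,5-dien-1-one F5 as its hydrochloride. Hydrolysis in warm water returns to the route at 16.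

Step 10. Homo-coupling of 19 through 21 and exchange of the methylene bridges by retro-Michael and Michael equilibration may erode the cross-coupled product. The fallback sets out from 16 and fixes the bridge carbon on ring B before the coupling. Rieche formylation (Cl2CHOMe, TiCl4, CH2Cl2, −20 °C) of the last ring carbon gives the aldehyde 2-acetyl-6-[(3-butanoyl-5-formyl-2,4,6-trihydroxyphenyl)methyl]-3,5-dihydroxy-4,4-dimethylcyclohexa-2,5-dien-1-one F6. Reductive alkylation of 19 with F6 (L-proline, Hantzsch ester, CH2Cl2–EtOH, 23 °C; Knoevenagel condensation then transfer hydrogenation) should come back to the route at the target 22.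

Further compounds
F1 | step 6 | 1-(2,4,6-trihydroxyphenyl)butan-1-one | CCCC(=O)c1c(O)cc(O)cc1O
F2 | step 6 | 2-acetyl-3,5-dihydroxy-4,4-dimethylcyclohexa-2,5-dien-1-one | CC(=O)C1=C(O)C(C)(C)C(O)=CC1=O
F3 | step 6 | 2-acetyl-6-[(dimethylamino)methyl]-3,5-dihydroxy-4,4-dimethylcyclohexa-2,5-dien-1-one | CC(=O)C1=C(O)C(C)(C)C(O)=C(CN(C)C)C1=O
F4 | step 7 | 2-acetyl-3,5-dihydroxy-4,4-dimethyl-6-[(2,4,6-trihydroxyphenyl)methyl]cyclohexa-2,5-dien-1-one | CC(=O)C1=C(O)C(C)(C)C(O)=C(Cc2c(O)cc(O)cc2O)C1=O
F5 | step 7 | 2-acetyl-6-{[3-(1-iminobutyl)-2,4,6-trihydroxyphenyl]methyl}-3,5-dihydroxy-4,4-dimethylcyclohexa-2,5-dien-1-one | CCCC(=N)c1c(O)c(CC2=C(O)C(C)(C)C(O)=C(C(C)=O)C2=O)c(O)cc1O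
F6 | step 10 | 2-acetyl-6-[(3-butanoyl-5-formyl-2,4,6-trihydroxyphenyl)methyl]-3,5-dihydroxy-4,4-dimethylcyclohexa-2,5-dien-1-one | CCCC(=O)c1c(O)c(CC2=C(O)C(C)(C)C(O)=C(C(C)=O)C2=O)c(O)c(C=O)c1O
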